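The last ring to be closed is the cyclopentanone (C1, C2, C3, C3a, C7a in hexahydroindene numbering), disconnected at C1–C2. Both of its α-carbons (C1, C3) are enolisable and the target's all-trans arrangement is the thermodynamic one, so only the trans ring fusion has to be set in advance. The key step is a one-pot Dieckmann cyclisation/C-ethylation of a fully substituted cyclohexene carrying trans-diequatorial CH(Et)CO2Me and CH2CO2tBu arms on the future C3a and C7a. Acid then cleaves both tert-butyl esters, decarboxylates, and base equilibrates C1/C3. The cyclohexene, with its vicinal quaternary carbons C4/C5, comes from an asymmetric Robinson annulation followed by substrate-controlled conjugate additions.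

Key step: step 10

Remark: the (R)-BINAP palladium aqua complex is assumed to give the (R)-adduct 4; if the opposite sense is found, the (S)-ligand is used.
Remark: compounds 5–16 are numbered as cyclohexene carboxylates (C1 = ester-bearing quaternary carbon); compounds 17–21 use the hexahydro-1H-indene numbering of the target.

Step 1
Reactants: 1 tert-butyl 3-oxopentanoate
Product: 2 tert-butyl 2-ethyl-3-oxopentanoate (racemic)
Conditions: EtI, K2CO3, acetone, reflux
Reagents that add atoms: iodoethane, CCI
Why: C-alkylation of the β-keto ester enolate (acetoacetic ester alkylation) should give the mono-ethyl compound, whose stereocentre is labile and is fixed only in step 2.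

Step 2
Reactants: 2 tert-butyl 2-ethyl-3-oxopentanoate; 3 but-3-en-2-one
Product: 4 tert-butyl (2R)-2-ethyl-5-oxo-2-propanoylhexanoate
Conditions: [Pd((R)-BINAP)(OH2)2](OTf)2 (5 mol %), THF, −20 °C
Reagents that add atoms: none
Why: Catalytic enantioselective Michael addition of an α-substituted tert-butyl β-keto ester to an enone through a chiral square-planar palladium enolate, whose ligand shields one enolate face and sets the quaternary centre (future C4).

Step 3
Reactants: 4 tert-butyl (2R)-2-ethyl-5-oxo-2-propanoylhexanoate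
Product: 5 tert-butyl (1R)-1,2-diethyl-4-oxocyclohex-2-ene-1-carboxylate
Conditions: pyrrolidine (cat.), AcOH (cat.), PhMe, 60 °C
Reagents that add atoms: none
Why: Enamine-mediated intramolecular aldol condensation (second half of a Robinson annulation), in which the enamine of the unhindered methyl ketone attacks the propanoyl carbonyl and dehydration gives the conjugated enone without touching the quaternary centre.

Step 4
Reactants: 5 tert-butyl (1R)-1,2-diethyl-4-oxocyclohex-2-ene-1-carboxylate
Product: 6 tert-butyl (1R)-1,2-diethyl-4-oxocyclohexa-2,5-diene-1-carboxylate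
Conditions: DDQ, 1,4-dioxane, 100 °C
Reagents that add atoms: none
Why: DDQ dehydrogenation of a 4,4-disubstituted cyclohexenone to the cross-conjugated dienone, which can only occur across C5–C6 because C1 is quaternary.

Step 5
Reactants: 7 methyl butanoate
Product: 8 1-methoxy-1-(trimethylsilyloxy)but-1-ene (E/Z mixture)
Conditions: LDA, THF, −78 °C; TMSCl, −78 °C to rt
Reagents that add atoms: chlorotrimethylsilane, C[Si](C)(C)Cl
Why: Kinetic ester enolisation and O-silylation should give the ketene silyl acetal, whose geometry is irrelevant because the derived stereocentre is equilibrated at the end.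

Step 6
Reactants: 6 tert-butyl (1R)-1,2-diethyl-4-oxocyclohexa-2,5-diene-1-carboxylate; 8 1-methoxy-1-(trimethylsilyloxy)but-1-ene
Product: 10 tert-butyl (1R,6R)-1,2-diethyl-6-[(2RS)-1-methoxy-1-oxobutan-2-yl]-4-oxocyclohex-2-ene-1-carboxylate, via silyl enol ether 9 (not isolated)
Conditions: TrSbCl6 (5 mol %), CH2Cl2, −78 °C; then 1 M HCl, THF, 0 °C
Reagents that add atoms: none
Why: Mukaiyama–Michael addition at C6, the only unsubstituted β-carbon, is expected anti to the bulky, electron-withdrawing CO2tBu group on the flat dienone (torsional and polar control), which sets the future C3a; the side-chain CH is carried on as an epimer mixture.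

Step 7
Reactants: 10 tert-butyl (1R,6R)-1,2-diethyl-6-[(2RS)-1-methoxy-1-oxobutan-2-yl]-4-oxocyclohex-2-ene-1-carboxylate; 11 tert-butyl bromoacetate
Product: 12 tert-butyl (1R,5S,6R)-5-(2-tert-butoxy-2-oxoethyl)-1,2-diethyl-6-[(2RS)-1-methoxy-1-oxobutan-2-yl]-4-oxocyclohex-2-ene-1-carboxylate
Conditions: LDA (1.05 equiv), THF, −78 °C; 11, DMPU, −78 to −20 °C
Reagents that add atoms: none
Why: Kinetic α′-deprotonation of the enone and enolate alkylation, in which the electrophile should enter trans to the adjacent C6 side chain (trans-2,3-disubstitution), setting the future C7a.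

Step 8
Reactants: 12 tert-butyl (1R,5S,6R)-5-(2-tert-butoxy-2-oxoethyl)-1,2-diethyl-6-[(2RS)-1-methoxy-1-oxobutan-2-yl]-4-oxocyclohex-2-ene-1-carboxylate; 13 (E)-(2-bromoethenyl)benzene
Product: 15 tert-butyl (1R,2S,5S,6R)-5-(2-tert-butoxy-2-oxoethyl)-1,2-diethyl-6-[(2RS)-1-methoxy-1-oxobutan-2-yl]-2-[(E)-2-phenylethenyl]-4-(trifluoromethylsulfonyloxy)cyclohex-3-ene-1-carboxylate, via silyl enol ether 14 (not isolated)
Conditions: 13, Mg, THF (Grignard reagent); CuI·2LiCl (10 mol %), TMSCl, THF, −40 to 0 °C; then CsF, PhNTf2, DME, rt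
Reagents that add atoms: N-phenylbis(trifluoromethanesulfonimide), O=S(=O)(N(c1ccccc1)S(=O)(=O)C(F)(F)F)C(F)(F)F; chlorotrimethylsilane, C[Si](C)(C)Cl (silyl group present only in 14)
Why: Copper-catalysed, chlorosilane-accelerated 1,4-addition of the alkenyl Grignard reagent should occur by axial attack on the half-chair with both side chains equatorial and the C1 ethyl axial, anti to that ethyl and trans to the C6 substituent, placing the styryl group cis to CO2tBu (future C5); the regiodefined silyl enol ether is then converted into the enol triflate by fluoride and PhNTf2.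

Step 9
Reactants: 15 the enol triflate from step 8
Product: 16 tert-butyl (1R,2S,5S,6R)-5-(2-tert-butoxy-2-oxoethyl)-1,2,4-triethyl-6-[(2RS)-1-methoxy-1-oxobutan-2-yl]-2-[(E)-2-phenylethenyl]cyclohex-3-ene-1-carboxylate
Conditions: Et2Zn, PdCl2(dppf) (5 mol %), THF, 50 °C
Reagents that add atoms: diethylzinc, CC[Zn]CC
Why: Negishi sp2–sp3 cross-coupling of the enol triflate (the bidentate ligand suppresses β-hydride elimination) fixes the trisubstituted ring alkene regiospecifically and touches no stereocentre.

Step 10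
Reactants: 16 the cyclohexene triester from step 9
Product: 18 di-tert-butyl (3aR,4R,5S,7aS)-1,3,4,5,7-pentaethyl-2-oxo-5-[(E)-2-phenylethenyl]-2,3,3a,4,5,7a-hexahydro-1H-indene-1,4-dicarboxylate (C1/C3 epimers), via potassium enolate 17 (not isolated)
Conditions: t-BuOK (1.1 equiv), THF, 0 °C to rt; then EtI, DMF, rt
Reagents that add atoms: iodoethane, CCI
Why: tert-Butoxide deprotonates the CH2CO2tBu arm, the ester enolate adds to the methyl ester carbonyl of the other arm, loss of methoxide gives the β-keto ester as its stabilised enolate, and this is C-ethylated by EtI (Dieckmann condensation followed by acetoacetic-ester-type alkylation; the closest precedent is the closure of trans-cyclohexane-1,2-diacetates to trans-hexahydroindan-2-ones). The ring closes by a 5-exo-trig acyl substitution (C1 enolate carbon onto the C2 carbonyl), and the trans ring fusion is not created here but inherited from the trans-diequatorial arms on C3a and C7a. The new quaternary C1 forms without control and C3 is carried as a mixture; both are α to the ketone and are corrected thermodynamically in step 11, which makes the closure stereoconvergent. The step needs regioselectivity between the two possible Claisen modes, which is secured because the tert-butyl esters (on the arm and on quaternary C4) are poor electrophiles and because only attack of the CH2 enolate on the methyl ester gives a product that is trapped as a doubly stabilised enolate. C- over O-ethylation is favoured by the soft iodide electrophile, and close to one equivalent of base avoids a second alkylation at C3.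

Step 11
Reactants: 18 the β-keto diester from step 10
Product: 21 (1S,3S,3aR,4R,5S,7aR)-1,3,4,5,7-pentaethyl-2-oxo-5-[(E)-2-phenylethenyl]-2,3,3a,4,5,7a-hexahydro-1H-indene-4-carboxylic acid (CNP0132298.1), via β-keto diacid 19 (not isolated), via C1/C3-epimeric keto acid 20 (not isolated)
Conditions: TFA/CH2Cl2 (1:4), 0 °C to rt; PhMe, 80 °C; then DBU, CH2Cl2, rt; aq. citric acid
Reagents that add atoms: none
Why: Acidolysis of both tert-butyl esters, thermal decarboxylation of the β-keto acid through its enol, and base-mediated equilibration of the two enolisable α-centres should give the all-trans cyclopentanone, in which each ethyl is trans to the adjacent ring-fusion bond (thermodynamic control of C1 and C3).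

Compound list
1 | tert-butyl 3-oxopentanoate | CCC(=O)CC(=O)OC(C)(C)C | starting material
2 | tert-butyl 2-ethyl-3-oxopentanoate (racemic) | CCC(=O)C(CC)C(=O)OC(C)(C)C | intermediate
3 | but-3-en-2-one | CC(=O)C=C | starting material
4 | tert-butyl (2R)-2-ethyl-5-oxo-2-propanoylhexanoate | CCC(=O)[C@](CC)(C(=O)OC(C)(C)C)CCC(C)=O | intermediate
5 | tert-butyl (1R)-1,2-diethyl-4-oxocyclohex-2-ene-1-carboxylate | O=C1C=C(CC)[C@](CC)(C(=O)OC(C)(C)C)CC1 | intermediate
6 | tert-butyl (1R)-1,2-diethyl-4-oxocyclohexa-2,5-diene-1-carboxylate | O=C1C=C(CC)[C@](CC)(C(=O)OC(C)(C)C)C=C1 | intermediate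
7 | methyl butanoate | CCCC(=O)OC | starting material
8 | 1-methoxy-1-(trimethylsilyloxy)but-1-ene (E/Z mixture) | CCC=C(OC)O[Si](C)(C)C | intermediate
9 | tert-butyl (1R,6R)-1,2-diethyl-6-(1-methoxy-1-oxobutan-2-yl)-4-(trimethylsilyloxy)cyclohexa-2,4-diene-1-carboxylate (side chain trans to CO2tBu; side-chain CH epimers) | C[Si](C)(C)OC1C=C(CC)[C@](CC)(C(=O)OC(C)(C)C)[C@@H](C(CC)C(=O)OC)C=1 | intermediate
10 | tert-butyl (1R,6R)-1,2-diethyl-6-[(2RS)-1-methoxy-1-oxobutan-2-yl]-4-oxocyclohex-2-ene-1-carboxylate (side chain trans to CO2tBu) | O=C1C=C(CC)[C@](CC)(C(=O)OC(C)(C)C)[C@@H](C(CC)C(=O)OC)C1 | intermediate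
11 | tert-butyl bromoacetate | BrCC(=O)OC(C)(C)C | starting material
12 | tert-butyl (1R,5S,6R)-5-(2-tert-butoxy-2-oxoethyl)-1,2-diethyl-6-[(2RS)-1-methoxy-1-oxobutan-2-yl]-4-oxocyclohex-2-ene-1-carboxylate (C5 and C6 side chains trans) | O=C1C=C(CC)[C@](CC)(C(=O)OC(C)(C)C)[C@@H](C(CC)C(=O)OC)[C@@H]1CC(=O)OC(C)(C)C | intermediate
13 | (E)-(2-bromoethenyl)benzene | Br/C=C/c1ccccc1 | starting material
14 | tert-butyl (1R,2S,5S,6R)-5-(2-tert-butoxy-2-oxoethyl)-1,2-diethyl-6-(1-methoxy-1-oxobutan-2-yl)-2-[(E)-2-phenylethenyl]-4-(trimethylsilyloxy)cyclohex-3-ene-1-carboxylate (styryl cis to CO2tBu) | C[Si](C)(C)OC1=C[C@@](/C=C/c2ccccc2)(CC)[C@](CC)(C(=O)OC(C)(C)C)[C@@H](C(CC)C(=O)OC)[C@@H]1CC(=O)OC(C)(C)C | intermediate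
15 | tert-butyl (1R,2S,5S,6R)-5-(2-tert-butoxy-2-oxoethyl)-1,2-diethyl-6-[(2RS)-1-methoxy-1-oxobutan-2-yl]-2-[(E)-2-phenylethenyl]-4-(trifluoromethylsulfonyloxy)cyclohex-3-ene-1-carboxylate | O=S(=O)(OC1=C[C@@](/C=C/c2ccccc2)(CC)[C@](CC)(C(=O)OC(C)(C)C)[C@@H](C(CC)C(=O)OC)[C@@H]1CC(=O)OC(C)(C)C)C(F)(F)F | intermediate
16 | tert-butyl (1R,2S,5S,6R)-5-(2-tert-butoxy-2-oxoethyl)-1,2,4-triethyl-6-[(2RS)-1-methoxy-1-oxobutan-2-yl]-2-[(E)-2-phenylethenyl]cyclohex-3-ene-1-carboxylate | CCC1=C[C@@](/C=C/c2ccccc2)(CC)[C@](CC)(C(=O)OC(C)(C)C)[C@@H](C(CC)C(=O)OC)[C@@H]1CC(=O)OC(C)(C)C | intermediate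
17 | potassium enolate of di-tert-butyl 3,4,5,7-tetraethyl-2-oxo-5-[(E)-2-phenylethenyl]-2,3,3a,4,5,7a-hexahydro-1H-indene-1,4-dicarboxylate (trans-fused; C3 epimers) | CCC1=C[C@@](/C=C/c2ccccc2)(CC)[C@](CC)(C(=O)OC(C)(C)C)[C@@H]2[C@@H]1C(C(=O)OC(C)(C)C)=C([O-])C2CC.[K+] | intermediate
18 | di-tert-butyl (3aR,4R,5S,7aS)-1,3,4,5,7-pentaethyl-2-oxo-5-[(E)-2-phenylethenyl]-2,3,3a,4,5,7a-hexahydro-1H-indene-1,4-dicarboxylate (C1/C3 epimers) | CCC1=C[C@@](/C=C/c2ccccc2)(CC)[C@](CC)(C(=O)OC(C)(C)C)[C@@H]2[C@@H]1C(CC)(C(=O)OC(C)(C)C)C(=O)C2CC | intermediate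
19 | (3aR,4R,5S,7aS)-1,3,4,5,7-pentaethyl-2-oxo-5-[(E)-2-phenylethenyl]-2,3,3a,4,5,7a-hexahydro-1H-indene-1,4-dicarboxylic acid (C1/C3 epimers) | CCC1=C[C@@](/C=C/c2ccccc2)(CC)[C@](CC)(C(=O)O)[C@@H]2[C@@H]1C(CC)(C(=O)O)C(=O)C2CC | intermediate
20 | (3aR,4R,5S,7aR)-1,3,4,5,7-pentaethyl-2-oxo-5-[(E)-2-phenylethenyl]-2,3,3a,4,5,7a-hexahydro-1H-indene-4-carboxylic acid (C1/C3 epimer mixture) | CCC1=C[C@@](/C=C/c2ccccc2)(CC)[C@](CC)(C(=O)O)[C@@H]2[C@@H]1C(CC)C(=O)C2CC | intermediate
21 | (1S,3S,3aR,4R,5S,7aR)-1,3,4,5,7-pentaethyl-2-oxo-5-[(E)-2-phenylethenyl]-2,3,3a,4,5,7a-hexahydro-1H-indene-4-carboxylic acid | CCC1=C[C@@](/C=C/c2ccccc2)(CC)[C@](CC)(C(=O)O)[C@@H]2[C@@H]1[C@H](CC)C(=O)[C@H]2CC | target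

Total step count: 11. Longest linear sequence: 10 steps (steps 1–4 and 6–11); step 5 prepares reagent 8.

Steps most likely to fail

Step 8. The 1,4-addition has to create a quaternary carbon next to an existing quaternary carbon, so the alkenyl copper species may add too slowly and enolisation or 1,2-addition may take over; the Grignard formation may also erode the E geometry. The fallback sets out from 12 and uses a much smaller sp nucleophile. Nickel-catalysed conjugate addition of dimethyl(phenylethynyl)aluminium (Ni(acac)2/DIBAL-H, Et2O) should give the β-alkynyl ketone F1 with the same facial preference. Ruthenium-catalysed trans-hydrogenation of the alkyne ([Cp*Ru(cod)Cl], H2) should then give the (E)-styryl ketone F2. Kinetic enolisation at the CH2 next to the new quaternary carbon (KHMDS, −78 °C) and trapping with PhNTf2 returns to the route at 15.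

Step 6. Facial discrimination on the flat dienone rests only on the difference between ethyl and CO2tBu at C1 and may be poor or reversed. The fallback sets out from 6 and replaces substrate control by catalyst control. Iminium-catalysed Michael addition of dimethyl malonate with a 9-amino-9-deoxy-epi-cinchona primary amine salt (the pseudo-enantiomer that attacks anti to CO2tBu) should give the malonate adduct F3. Ethylation of the malonate carbon (Cs2CO3, EtI, DMF) gives the ethylmalonate F4, and Krapcho demethoxycarbonylation (LiCl, wet DMSO, 140 °C) returns to the route at 10.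

Step 2. With an acyclic donor that carries an α-ethyl and a propanoyl group, catalyst turnover or enantioselectivity may be insufficient. The fallback sets out from 2 (with 3) and replaces asymmetric catalysis by resolution. Base-catalysed Michael addition (cat. t-BuOK, t-BuOH) gives the racemic diketo ester F5, and pyrrolidine/AcOH cyclisation gives the racemic enone F6. Preparative chiral SFC returns to the route at 5, and the antipodal enone F7 is set aside.

Further compounds
F1 | step 8 | tert-butyl 5-(2-tert-butoxy-2-oxoethyl)-1,2-diethyl-6-(1-methoxy-1-oxobutan-2-yl)-4-oxo-2-(phenylethynyl)cyclohexane-1-carboxylate (configuration as in 15, alkynyl cis to CO2tBu) | O=C1C[C@@](C#Cc2ccccc2)(CC)[C@](CC)(C(=O)OC(C)(C)C)[C@@H](C(CC)C(=O)OC)[C@@H]1CC(=O)OC(C)(C)C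
F2 | step 8 | tert-butyl 5-(2-tert-butoxy-2-oxoethyl)-1,2-diethyl-6-(1-methoxy-1-oxobutan-2-yl)-4-oxo-2-[(E)-2-phenylethenyl]cyclohexane-1-carboxylate (configuration as in 15) | O=C1C[C@@](/C=C/c2ccccc2)(CC)[C@](CC)(C(=O)OC(C)(C)C)[C@@H](C(CC)C(=O)OC)[C@@H]1CC(=O)OC(C)(C)C
F3 | step 6 | tert-butyl (1R,6R)-6-(1,3-dimethoxy-1,3-dioxopropan-2-yl)-1,2-diethyl-4-oxocyclohex-2-ene-1-carboxylate | O=C1C=C(CC)[C@](CC)(C(=O)OC(C)(C)C)[C@@H](C(C(=O)OC)C(=O)OC)C1
F4 | step 6 | dimethyl 2-ethyl-2-[(1S,2R)-2-(tert-butoxycarbonyl)-2,3-diethyl-5-oxocyclohex-3-en-1-yl]propanedioate (ring configuration as in 10) | O=C1C=C(CC)[C@](CC)(C(=O)OC(C)(C)C)[C@@H](C(CC)(C(=O)OC)C(=O)OC)C1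
F5 | step 2 | tert-butyl 2-ethyl-5-oxo-2-propanoylhexanoate (racemic) | CCC(=O)C(CC)(CCC(C)=O)C(=O)OC(C)(C)C
F6 | step 2 | tert-butyl 1,2-diethyl-4-oxocyclohex-2-ene-1-carboxylate (racemic) | O=C1C=C(CC)C(CC)(C(=O)OC(C)(C)C)CC1
F7 | step 2 | tert-butyl (1S)-1,2-diethyl-4-oxocyclohex-2-ene-1-carboxylate | O=C1C=C(CC)[C@@](CC)(C(=O)OC(C)(C)C)CC1
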